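## Retrosynthetic overview

1. C-2–C-1' bond (sets C-2): the (2S)-flavanone comes from a chromone (rings A and C, bought as 7-hydroxychromone) and a chroman-6-ylboronic acid (rings B and D). They are joined by rhodium-catalysed asymmetric 1,4-addition.
2. C-8 prenyl and 7-OH come from a 7-O-(1,1-dimethylallyl) ether by aromatic Claisen rearrangement in the last step, so this ether is also the only phenol protection.
3. Ring D is cut at ArCH2–CH2 and O–CMe2 together, giving an o-quinone methide of ring B plus isobutene ([4+2]). The neighbouring C-prenyl group comes from an O-(1,1-dimethylallyl) ether on the same oxygen ([3,3]). Both events run in one operation from a benzyl acetate.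
4. Enabling feature: O-1 of ring D sits between two substituted ortho carbons, C-4a (bearing the benzylic C-4 methylene) and C-8 (bearing prenyl). O-1/C-8a/C-4a/C-4 is therefore a latent O=C–C=CH2 heterodiene, C-2(Me2)/C-3 is isobutene, and the prenyl group is the [3,3] image of an ether on O-1. The para carbon C-6, the later link to the flavanone, carries bromine.
5. Ring order: rings A, B and C are bought, ring D is formed in step 4, and no further ring closure is needed.

Key step: step 4

Assumption: the sense of induction in step 7 is taken from the usual quadrant model of (S)-configured biaryl diphosphine–rhodium catalysts, where the (S)-ligand gives (S)-3-arylcyclohexanones, spatially equivalent to the (2S)-flavanone. If the chromone responds in the opposite sense, the (R)-ligand is used.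

## Route

Step 1
Reactants: 1 2-methylbut-3-en-2-ol
Product: 2 tert-butyl 2-methylbut-3-en-2-yl carbonate
Conditions: n-BuLi (1.05 equiv), THF, −78 to 0 °C; Boc2O, 0 °C to rt; H2O quench
Reagents that add atoms: di-tert-butyl dicarbonate, CC(C)(C)OC(=O)OC(=O)OC(C)(C)C
Why: Acylation of an alkoxide (nucleophilic acyl substitution), in which the lithium alkoxide of the tertiary allylic alcohol attacks Boc2O and the expelled tert-butyl carbonate anion collapses to CO2 and tert-butoxide, making the step irreversible.

Step 2
Reactants: 3 4-bromo-2-(hydroxymethyl)phenol (5-bromo-2-hydroxybenzyl alcohol); 2 tert-butyl 2-methylbut-3-en-2-yl carbonate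
Product: 4 [5-bromo-2-(2-methylbut-3-en-2-yloxy)phenyl]methanol
Conditions: Pd(PPh3)4 (2 mol%), THF, 0 °C
Reagents that add atoms: none
Why: Tsuji–Trost O-allylation, in which zerovalent palladium ionises the tertiary carbonate to a 1,1-dimethyl-π-allyl complex and tert-butoxide, only the phenol is deprotonated, and under kinetic control at 0 °C the phenoxide attacks the more substituted allyl terminus to give the branched ether, leaving the primary alcohol and the electron-rich aryl bromide untouched.

Step 3
Reactants: 4 [5-bromo-2-(2-methylbut-3-en-2-yloxy)phenyl]methanol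
Product: 5 5-bromo-2-(2-methylbut-3-en-2-yloxy)benzyl acetate
Conditions: Ac2O, pyridine, DMAP (cat.), CH2Cl2, 0 °C to rt
Reagents that add atoms: acetic anhydride, CC(=O)OC(C)=O
Why: DMAP-catalysed O-acetylation in a basic medium that spares the acid-labile tertiary allyl ether, and because the phenol oxygen is capped the benzyl acetate cannot yet eliminate to a quinone methide and can be stored.

Step 4
Reactants: 5 5-bromo-2-(2-methylbut-3-en-2-yloxy)benzyl acetate; 6 isobutene (2-methylpropene)
Product: 10 6-bromo-2,2-dimethyl-8-(3-methylbut-2-en-1-yl)-3,4-dihydro-2H-chromene, via Claisen dienone 7 (not isolated), via prenylphenol acetate 8 (not isolated), via o-quinone methide 9 (not isolated)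
Conditions: isobutene (50 equiv, condensed in), 2,6-lutidine (1.5 equiv), toluene (0.05 M), steel autoclave, 135 °C
Reagents that add atoms: none
Why: Proposed new method: an aromatic Claisen rearrangement is made the gate that releases an o-quinone methide, the reasoning being that the [3,3] shift of the O-(1,1-dimethylallyl) group of 5 can end only at the single hydrogen-bearing ortho carbon (dienone 7, then phenol 8 by tautomerisation), that only 8 has the free OH next to CH2OAc needed for lutidine-assisted 1,4-elimination of acetic acid to 9, and that 9 is then taken up by isobutene in an inverse-electron-demand hetero-Diels–Alder reaction. The closest known reaction types are the thermal Claisen rearrangement of aryl 1,1-dimethylallyl ethers to o-prenylphenols, the thermal or amine-induced formation of o-quinone methides from o-hydroxybenzyl acetates, and the [4+2] cycloaddition of o-quinone methides to 1,1-disubstituted alkenes that gives 2,2-disubstituted chromans; only their coupling in one operation is new. The one ring that is closed, the dihydropyran ring D, forms by intermolecular [4+2] cycloaddition of the O=C–C=CH2 heterodiene of 9 to the C=C of isobutene, which makes the ArCH2–CH2 and the O–CMe2 bonds together and is driven by rearomatisation of ring B. No stereocenter remains in 10 (the sp3 carbon of 7 is transient and is lost on enolisation), so no stereocontrol is needed. Regioselectivity of the cycloaddition follows from matched polarisation, the nucleophilic CH2 terminus of isobutene meeting the electrophilic exocyclic methylene while the carbon that can bear tertiary cationic character binds oxygen, and regioselectivity of the Claisen step follows from the substitution pattern, with CH2OAc on one ortho carbon and bromine on the para carbon. Chemoselectivity for isobutene over the prenyl double bonds and over self-condensation of 9 is secured by the large excess of isobutene, by the low stationary concentration of 9 that the rate-limiting Claisen step enforces, and by the fact that every ortho and para position of phenol 8 is occupied.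

Step 5
Reactants: 10 6-bromo-2,2-dimethyl-8-(3-methylbut-2-en-1-yl)-3,4-dihydro-2H-chromene
Product: 11 [2,2-dimethyl-8-(3-methylbut-2-en-1-yl)-3,4-dihydro-2H-chromen-6-yl]boronic acid
Conditions: n-BuLi, THF, −78 °C; B(OiPr)3, −78 °C to rt; 1 M HCl, 0 °C
Reagents that add atoms: triisopropyl borate, CC(C)OB(OC(C)C)OC(C)C; water, O
Why: Halogen–lithium exchange followed by electrophilic borylation and hydrolysis, the exchange at −78 °C being faster than deprotonation of the allylic benzylic CH2, and the brief cold acid work-up being harmless because no free phenol stands next to the prenyl group.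

Step 6
Reactants: 12 7-hydroxy-4H-chromen-4-one (7-hydroxychromone); 2 tert-butyl 2-methylbut-3-en-2-yl carbonate
Product: 13 7-(2-methylbut-3-en-2-yloxy)-4H-chromen-4-one
Conditions: Pd(PPh3)4 (2 mol%), THF, 0 °C, quenched at full conversion
Reagents that add atoms: none
Why: Tsuji–Trost O-allylation as in step 2, where low temperature and a short reaction time keep the kinetically formed branched ether from re-ionising and drifting to the linear prenyl ether.

Step 7
Reactants: 11 [2,2-dimethyl-8-(3-methylbut-2-en-1-yl)-3,4-dihydro-2H-chromen-6-yl]boronic acid (1.5 equiv); 13 7-(2-methylbut-3-en-2-yloxy)-4H-chromen-4-one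
Product: 14 (2S)-2-[2,2-dimethyl-8-(3-methylbut-2-en-1-yl)-3,4-dihydro-2H-chromen-6-yl]-7-(2-methylbut-3-en-2-yloxy)-2,3-dihydro-4H-chromen-4-one
Conditions: [Rh(OH)(cod)]2 (2.5 mol%), (S)-MeO-F12-BIPHEP [(S)-6,6'-dimethoxy-2,2'-bis(bis(3,4,5-trifluorophenyl)phosphino)-1,1'-biphenyl, 5.5 mol%], toluene/H2O (10:1), 25 °C
Reagents that add atoms: none
Why: Hayashi–Miyaura reaction on a chromone, a substrate class on which electron-poor biaryl diphosphines are known to work at room temperature, in which transmetalation gives an aryl complex of monovalent rhodium, the enantioface-selective insertion of C-2=C-3 inside the pocket of the (S)-ligand sets C-2 as S, and hydrolysis of the rhodium enolate releases 14, while the unhindered boron position of 11 favours transmetalation and the neopentyl-type vinyl group and the trisubstituted alkene are far poorer acceptors than the enone.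

Step 8
Reactants: 14 (2S)-2-[2,2-dimethyl-8-(3-methylbut-2-en-1-yl)-3,4-dihydro-2H-chromen-6-yl]-7-(2-methylbut-3-en-2-yloxy)-2,3-dihydro-4H-chromen-4-one
Product: 16 (2S)-7-hydroxy-8-(3-methylbut-2-en-1-yl)-2-[2,2-dimethyl-8-(3-methylbut-2-en-1-yl)-3,4-dihydro-2H-chromen-6-yl]-2,3-dihydro-4H-chromen-4-one (CNP0272905.1), via Claisen dienone 15 (not isolated)
Conditions: toluene (degassed), argon, sealed tube, 120 °C
Reagents that add atoms: none
Why: Aromatic Claisen rearrangement, in which the [3,3] shift goes to C-8, the position favoured in 7-allyloxy chromanones, chromones and coumarins by the higher C-7–C-8 bond order, enolisation of 15 frees the 7-OH, and C-2 should keep its configuration because the medium is neutral and aprotic and ring B has no free para-hydroxyl to assist ring opening.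

## Compound list

1 | 2-methylbut-3-en-2-ol | CC(C)(O)C=C | starting material
2 | tert-butyl 2-methylbut-3-en-2-yl carbonate | C=CC(C)(C)OC(=O)OC(C)(C)C | intermediate
3 | 4-bromo-2-(hydroxymethyl)phenol | OCc1cc(Br)ccc1O | starting material
4 | [5-bromo-2-(2-methylbut-3-en-2-yloxy)phenyl]methanol | OCc1cc(Br)ccc1OC(C)(C)C=C | intermediate
5 | 5-bromo-2-(2-methylbut-3-en-2-yloxy)benzyl acetate | CC(=O)OCc1cc(Br)ccc1OC(C)(C)C=C | intermediate
6 | isobutene | CC(C)=C | starting material
7 | [3-bromo-5-(3-methylbut-2-en-1-yl)-6-oxocyclohexa-1,3-dien-1-yl]methyl acetate (racemic, transient) | CC(=O)OCC1=CC(Br)=CC(CC=C(C)C)C1=O | intermediate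
8 | 5-bromo-2-hydroxy-3-(3-methylbut-2-en-1-yl)benzyl acetate | CC(=O)OCc1cc(Br)cc(CC=C(C)C)c1O | intermediate
9 | 4-bromo-6-methylidene-2-(3-methylbut-2-en-1-yl)cyclohexa-2,4-dien-1-one | C=C1C=C(Br)C=C(CC=C(C)C)C1=O | intermediate
10 | 6-bromo-2,2-dimethyl-8-(3-methylbut-2-en-1-yl)-3,4-dihydro-2H-chromene | CC(C)=CCc1cc(Br)cc2c1OC(C)(C)CC2 | intermediate
11 | [2,2-dimethyl-8-(3-methylbut-2-en-1-yl)-3,4-dihydro-2H-chromen-6-yl]boronic acid | CC(C)=CCc1cc(B(O)O)cc2c1OC(C)(C)CC2 | intermediate
12 | 7-hydroxy-4H-chromen-4-one | O=c1ccoc2cc(O)ccc12 | starting material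
13 | 7-(2-methylbut-3-en-2-yloxy)-4H-chromen-4-one | C=CC(C)(C)Oc1ccc2c(=O)ccoc2c1 | intermediate
14 | (2S)-2-[2,2-dimethyl-8-(3-methylbut-2-en-1-yl)-3,4-dihydro-2H-chromen-6-yl]-7-(2-methylbut-3-en-2-yloxy)-2,3-dihydro-4H-chromen-4-one | CC(C)=CCc1cc([C@@H]2CC(=O)c3ccc(OC(C)(C)C=C)cc3O2)cc2c1OC(C)(C)CC2 | intermediate
15 | (2S)-2-[2,2-dimethyl-8-(3-methylbut-2-en-1-yl)-3,4-dihydro-2H-chromen-6-yl]-8-(3-methylbut-2-en-1-yl)-2,3-dihydro-4H-chromene-4,7(8H)-dione (C-8 undefined, transient) | CC(C)=CCc1cc([C@@H]2CC(=O)C3=C(O2)C(CC=C(C)C)C(=O)C=C3)cc2c1OC(C)(C)CC2 | intermediate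
16 | (2S)-7-hydroxy-8-(3-methylbut-2-en-1-yl)-2-[2,2-dimethyl-8-(3-methylbut-2-en-1-yl)-3,4-dihydro-2H-chromen-6-yl]-2,3-dihydro-4H-chromen-4-one | CC(C)=CCc1cc([C@@H]2CC(=O)c3ccc(O)c(CC=C(C)C)c3O2)cc2c1OC(C)(C)CC2 | target

## Step count and risks

Total step count: 8.
Longest linear sequence: 7 (steps 1, 2, 3, 4, 5, 7, 8).

Steps most likely to fail:

**1. Step 4 (Proposed new method:).**
- Risk: self-condensation of the o-quinone methide, or its capture by prenyl double bonds, may outrun cycloaddition to the weakly nucleophilic isobutene.
- Risk: the tertiary allyl group may be lost by acid-induced fragmentation before it has rearranged.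
- Fallback (known chemistry; the domino is taken apart and a different quinone methide precursor is used): it sets out from 4. Compound 4 is heated alone (toluene, 120 °C), so that only the Claisen rearrangement occurs, because hydroxide is too poor a leaving group at this temperature. This gives 4-bromo-2-(hydroxymethyl)-6-(3-methylbut-2-en-1-yl)phenol F1, which is isolated and purified. F1 is then heated with a large excess of isobutene in an autoclave at 170–180 °C. This is the established thermal dehydration of an o-hydroxybenzyl alcohol to the o-quinone methide 9 with [4+2] trapping. The fallback comes back to the route at 10.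

**2. Step 8.**
- Risk: incomplete regiocontrol between C-8 and C-6.
- Risk: slow thermal erosion of the configuration at C-2 through reversible opening of ring C.
- Fallback (the rearrangement is moved ahead of the stereocenter): it sets out from 13, which is rearranged at the achiral stage (xylene, 130 °C) to 7-hydroxy-8-(3-methylbut-2-en-1-yl)-4H-chromen-4-one F2, where regioisomers can be separated. Silylation (TBSCl, imidazole, DMF) gives 7-(tert-butyldimethylsilyloxy)-8-(3-methylbut-2-en-1-yl)-4H-chromen-4-one F3. The 1,4-addition of 11 under the conditions of step 7 gives the (2S)-configured silyl ether of the target F4. Buffered fluoride (Et3N·3HF, THF, 0 °C) removes the silyl group without base. The fallback comes back to the route at 16.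

**3. Step 7.**
- Risk: sluggish insertion into the donor-deactivated chromone.
- Risk: protodeboronation outrunning the addition.
- Risk: engagement of the terminal vinyl group of the ether by rhodium.
- Fallback (ring C is built from a chalcone and the enantiomers are then separated by catalysis): it sets out from 10.
  - Bromine–lithium exchange and DMF give 2,2-dimethyl-8-(3-methylbut-2-en-1-yl)-3,4-dihydro-2H-chromene-6-carbaldehyde F5.
  - Commercial 2,4-dihydroxyacetophenone and 2 (Pd(PPh3)4, THF, 0 °C; the chelated 2-OH stays free) give 1-[2-hydroxy-4-(2-methylbut-3-en-2-yloxy)phenyl]ethanone F6.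
  - Claisen–Schmidt condensation of F5 and F6 (KOH, EtOH, rt) gives the (E)-chalcone F7.
  - NaOAc in refluxing EtOH closes F7 to the racemic flavanone F8.
  - Kinetic resolution by asymmetric transfer hydrogenation (RuCl(p-cymene)[(R,R)-TsDPEN], HCO2H/Et3N, EtOAc, rt) reduces the (2R)-ketone to the cis-(2R,4R)-flavan-4-ol F9, which is removed by chromatography. The (2S)-ketone is left behind.
  - The fallback comes back to the route at 14.

## Further compounds

F1 | step 4 | 4-bromo-2-(hydroxymethyl)-6-(3-methylbut-2-en-1-yl)phenol | OCc1cc(Br)cc(CC=C(C)C)c1O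
F2 | step 8 | 7-hydroxy-8-(3-methylbut-2-en-1-yl)-4H-chromen-4-one | CC(C)=CCc1c(O)ccc2c(=O)ccoc12
F3 | step 8 | 7-(tert-butyldimethylsilyloxy)-8-(3-methylbut-2-en-1-yl)-4H-chromen-4-one | CC(C)=CCc1c(O[Si](C)(C)C(C)(C)C)ccc2c(=O)ccoc12
F4 | step 8 | (2S)-7-(tert-butyldimethylsilyloxy)-8-(3-methylbut-2-en-1-yl)-2-[2,2-dimethyl-8-(3-methylbut-2-en-1-yl)-3,4-dihydro-2H-chromen-6-yl]-2,3-dihydro-4H-chromen-4-one | CC(C)=CCc1cc([C@@H]2CC(=O)c3ccc(O[Si](C)(C)C(C)(C)C)c(CC=C(C)C)c3O2)cc2c1OC(C)(C)CC2
F5 | step 7 | 2,2-dimethyl-8-(3-methylbut-2-en-1-yl)-3,4-dihydro-2H-chromene-6-carbaldehyde | CC(C)=CCc1cc(C=O)cc2c1OC(C)(C)CC2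
F6 | step 7 | 1-[2-hydroxy-4-(2-methylbut-3-en-2-yloxy)phenyl]ethanone | CC(=O)c1ccc(OC(C)(C)C=C)cc1O
F7 | step 7 | (E)-3-[2,2-dimethyl-8-(3-methylbut-2-en-1-yl)-3,4-dihydro-2H-chromen-6-yl]-1-[2-hydroxy-4-(2-methylbut-3-en-2-yloxy)phenyl]prop-2-en-1-one | CC(C)=CCc1cc(/C=C/C(=O)c2ccc(OC(C)(C)C=C)cc2O)cc2c1OC(C)(C)CC2
F8 | step 7 | racemic 2-[2,2-dimethyl-8-(3-methylbut-2-en-1-yl)-3,4-dihydro-2H-chromen-6-yl]-7-(2-methylbut-3-en-2-yloxy)-2,3-dihydro-4H-chromen-4-one | CC(C)=CCc1cc(C2CC(=O)c3ccc(OC(C)(C)C=C)cc3O2)cc2c1OC(C)(C)CC2
F9 | step 7 | (2R,4R)-2-[2,2-dimethyl-8-(3-methylbut-2-en-1-yl)-3,4-dihydro-2H-chromen-6-yl]-7-(2-methylbut-3-en-2-yloxy)-3,4-dihydro-2H-chromen-4-ol | CC(C)=CCc1cc([C@H]2C[C@@H](O)c3ccc(OC(C)(C)C=C)cc3O2)cc2c1OC(C)(C)CC2
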